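**Retrosynthetic overview**
1. Target ⇐ spontaneous lactonisation of a γ-hydroxy acid ⇐ one-pot hydrogenolysis (two O-benzyl groups, two benzylic ring C–O bonds) of an 8-hydroxy furofuranone. This is the reductive furofuran opening of lignan biosynthesis (pinoresinol → secoisolariciresinol → lactone), with the 8-hydroxyl carried from the bicycle as in 8-hydroxypinoresinol/olivil. (Lignan numbering: guaiacyl arm C7–C8–C9, C9 = lactone C=O; syringyl arm C7′–C8′–C9′, C9′ = OCH2.)
2. C8–OH ⇐ enolate hydroxylation at the ring-fusion carbon of the furofuranone; the cis-fused bicycle allows only retention, which after ring opening means trans benzyl groups with OH cis to the syringylmethyl group.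
3. Furofuranone ⇐ pinoresinol-type double ring closure of a bis(α-hydroxybenzyl) γ-lactone: lactone transposition onto O–C7′, then capture of the C7 quinone-methide-type cation by the C9′ hydroxyl.
4. C7–C8 ⇐ lactone aldol with O-benzylvanillin; C7′–C8′ and the only catalyst-set stereocentre (C8′) ⇐ L-proline cross-aldol of methyl 4-oxobutanoate with O-benzylsyringaldehyde.
5. Rings in order: sacrificial γ-lactone (step 1) → both furofuranone rings in one operation (step 2) → the target γ-lactone in the last reductive cascade (step 4).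

Assumption: 1, 2 and 6 are bought as catalogue chemicals; the benzylic centres C7 and C7′ of 8–12 are drawn as the expected isomers, and any epimers at these two carbons converge in step 4, where both become CH2.

**Step 1**
Reactants: 1 4-(benzyloxy)-3,5-dimethoxybenzaldehyde; 2 methyl 4-oxobutanoate
Product: 5 (4R)-4-{(R)-[4-(benzyloxy)-3,5-dimethoxyphenyl](hydroxy)methyl}oxolan-2-one, via aldol aldehyde 3 (not isolated), via diol ester 4 (not isolated)
Conditions: L-proline (30 mol%), 2 (2.5 equiv, slow addition), DMF, 4 °C, 48 h; then MeOH, NaBH4, −20 °C; work-up, cat. PPTS, CH2Cl2, rt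
Reagents that add atoms: none
Why: Proline-catalysed enamine cross-aldol (anti-selective, hydrogen-bonded Zimmerman–Traxler-type transition state) of the aldehyde donor 2 with the non-enolisable acceptor 1 sets C8′ under catalyst control (L-proline gives the 2S α-carbon, which is the C8′ configuration of the target), and immediate borohydride reduction of the formyl group followed by lactonisation of the primary alcohol onto the ester gives 5 before the α-centre can epimerise.

**Step 2**
Reactants: 5 (4R)-4-{(R)-[4-(benzyloxy)-3,5-dimethoxyphenyl](hydroxy)methyl}oxolan-2-one; 6 4-(benzyloxy)-3-methoxybenzaldehyde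
Product: 10 (3R,3aR,6S,6aS)-3-[4-(benzyloxy)-3,5-dimethoxyphenyl]-6-[4-(benzyloxy)-3-methoxyphenyl]tetrahydro-1H,3H-furo[3,4-c]furan-1-one, via dilithium alkoxide-enolate 7 (not isolated), via aldol adduct 8 (not isolated), via transposed hydroxy lactone 9 (not isolated)
Conditions: LiN(SiMe3)2 (2.3 equiv), THF, −78 °C; 6 (1.2 equiv), −78 °C, 1 h; AcOH; evaporate; TFA (10 equiv), CH2Cl2, 0 °C, 1 h
Reagents that add atoms: none
Why: Directed lactone-enolate aldol adds 6 anti to the C8′ substituent, and acid then triggers the pinoresinol-type double closure, in which lactone transposition onto the C7′ hydroxyl frees the C9′ hydroxyl (a small equilibrium share of 9 is drained irreversibly) and this hydroxyl traps the C7 p-alkoxybenzyl (quinone-methide-type) cation by 5-exo SN1 etherification; only the trans-related C8/C8′ arms can give the cis-fused bicycle, and C7 (aryl exo under SN1 control) is erased in step 4.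

**Step 3**
Reactants: 10 (3R,3aR,6S,6aS)-3-[4-(benzyloxy)-3,5-dimethoxyphenyl]-6-[4-(benzyloxy)-3-methoxyphenyl]tetrahydro-1H,3H-furo[3,4-c]furan-1-one
Product: 12 (3R,3aR,6R,6aR)-3-[4-(benzyloxy)-3,5-dimethoxyphenyl]-6-[4-(benzyloxy)-3-methoxyphenyl]-6a-hydroxytetrahydro-1H,3H-furo[3,4-c]furan-1-one, via potassium enolate 11 (not isolated)
Conditions: KN(SiMe3)2 (1.2 equiv), THF, −78 °C, 30 min; 2-(benzenesulfonyl)-3-phenyloxaziridine (1.5 equiv), −78 °C, 1 h; AcOH
Reagents that add atoms: 2-(benzenesulfonyl)-3-phenyloxaziridine (Davis oxaziridine), O=S(=O)(N1OC1c1ccccc1)c1ccccc1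
Why: Davis enolate hydroxylation at the ring-fusion carbon, where the 3,7-dioxabicyclo[3.3.0]octane must stay cis-fused, so oxygen enters on the convex face in the place of H8 and the C8 configuration is dictated absolutely by C8′; β-elimination of the ring oxygen is a stereoelectronically disfavoured reverse 5-endo-trig process at −78 °C.

**Step 4**
Reactants: 12 (3R,3aR,6R,6aR)-3-[4-(benzyloxy)-3,5-dimethoxyphenyl]-6-[4-(benzyloxy)-3-methoxyphenyl]-6a-hydroxytetrahydro-1H,3H-furo[3,4-c]furan-1-one
Product: 14 (3S,4S)-3-hydroxy-4-[(4-hydroxy-3,5-dimethoxyphenyl)methyl]-3-[(4-hydroxy-3-methoxyphenyl)methyl]oxolan-2-one, via seco hydroxy acid 13 (not isolated)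
Conditions: H2 (4 bar), Pd(OH)2/C, THF–MeOH 1:1, 40 °C, 24 h; filter, concentrate (cat. PPTS, toluene, 50 °C if lactonisation is incomplete)
Reagents that add atoms: none
Why: Catalytic hydrogenolysis removes both benzyl ethers and cleaves the two benzylic ring C–O bonds (acyloxy C7′–O and p-hydroxybenzyl ether C7–O), the laboratory counterpart of the reductive furofuran opening in lignan biosynthesis, and the γ-hydroxy acid 13 closes spontaneously to the five-membered lactone; no stereocentre is touched, and the former ring-fusion relationship becomes trans benzyl groups with the hydroxyl cis to the syringylmethyl group.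

**Compound list**
1 | 4-(benzyloxy)-3,5-dimethoxybenzaldehyde | COc1cc(C=O)cc(OC)c1OCc1ccccc1 | starting material
2 | methyl 4-oxobutanoate | COC(=O)CCC=O | starting material
3 | methyl (3S,4R)-4-[4-(benzyloxy)-3,5-dimethoxyphenyl]-3-formyl-4-hydroxybutanoate | O=C[C@@H](CC(=O)OC)[C@@H](O)c1cc(OC)c(OCc2ccccc2)c(OC)c1 | intermediate
4 | methyl (3R,4R)-4-[4-(benzyloxy)-3,5-dimethoxyphenyl]-4-hydroxy-3-(hydroxymethyl)butanoate | OC[C@@H](CC(=O)OC)[C@@H](O)c1cc(OC)c(OCc2ccccc2)c(OC)c1 | intermediate
5 | (4R)-4-{(R)-[4-(benzyloxy)-3,5-dimethoxyphenyl](hydroxy)methyl}oxolan-2-one | O=C1C[C@@H]([C@@H](O)c2cc(OC)c(OCc3ccccc3)c(OC)c2)CO1 | intermediate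
6 | 4-(benzyloxy)-3-methoxybenzaldehyde | COc1cc(C=O)ccc1OCc1ccccc1 | starting material
7 | dilithium salt of 5 (C7′ alkoxide, lactone enolate) | [Li+].[Li+].[O-]C1=C[C@@H]([C@@H]([O-])c2cc(OC)c(OCc3ccccc3)c(OC)c2)CO1 | intermediate
8 | (3S,4R)-3-{[4-(benzyloxy)-3-methoxyphenyl](hydroxy)methyl}-4-{(R)-[4-(benzyloxy)-3,5-dimethoxyphenyl](hydroxy)methyl}oxolan-2-one (both epimers at the new carbinol carbon C7) | O=C1[C@H](C(O)c2ccc(OCc3ccccc3)c(OC)c2)[C@@H]([C@@H](O)c2cc(OC)c(OCc3ccccc3)c(OC)c2)CO1 | intermediate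
9 | (3S,4R,5R)-5-[4-(benzyloxy)-3,5-dimethoxyphenyl]-3-{[4-(benzyloxy)-3-methoxyphenyl](hydroxy)methyl}-4-(hydroxymethyl)oxolan-2-one (both C7 epimers) | O=C1O[C@@H](c2cc(OC)c(OCc3ccccc3)c(OC)c2)[C@@H](CO)[C@H]1C(O)c1ccc(OCc2ccccc2)c(OC)c1 | intermediate
10 | (3R,3aR,6S,6aS)-3-[4-(benzyloxy)-3,5-dimethoxyphenyl]-6-[4-(benzyloxy)-3-methoxyphenyl]tetrahydro-1H,3H-furo[3,4-c]furan-1-one | O=C1O[C@@H](c3cc(OC)c(OCc4ccccc4)c(OC)c3)[C@H]2CO[C@H](c3ccc(OCc4ccccc4)c(OC)c3)[C@@H]12 | intermediate
11 | potassium enolate of 10 (C1–C6a enolate) | [K+].[O-]C1=C2[C@@H](c3ccc(OCc4ccccc4)c(OC)c3)OC[C@@H]2[C@H](c2cc(OC)c(OCc3ccccc3)c(OC)c2)O1 | intermediate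
12 | (3R,3aR,6R,6aR)-3-[4-(benzyloxy)-3,5-dimethoxyphenyl]-6-[4-(benzyloxy)-3-methoxyphenyl]-6a-hydroxytetrahydro-1H,3H-furo[3,4-c]furan-1-one | O=C1O[C@@H](c3cc(OC)c(OCc4ccccc4)c(OC)c3)[C@H]2CO[C@H](c3ccc(OCc4ccccc4)c(OC)c3)[C@@]12O | intermediate
13 | (2S,3S)-2-hydroxy-3-(hydroxymethyl)-4-(4-hydroxy-3,5-dimethoxyphenyl)-2-[(4-hydroxy-3-methoxyphenyl)methyl]butanoic acid | OC(=O)[C@](O)(Cc1ccc(O)c(OC)c1)[C@H](CO)Cc1cc(OC)c(O)c(OC)c1 | intermediate
14 | (3S,4S)-3-hydroxy-4-[(4-hydroxy-3,5-dimethoxyphenyl)methyl]-3-[(4-hydroxy-3-methoxyphenyl)methyl]oxolan-2-one | COc1cc(C[C@@]2(O)C(=O)OC[C@@H]2Cc2cc(OC)c(O)c(OC)c2)ccc1O | target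

**Step count**
Total steps: 4. Longest linear sequence: 4 steps (1 → 5 → 10 → 12 → 14).

**Three steps most likely to fail, each with a fallback**

Step 2. The acid stage can divert to Friedel–Crafts closure onto the electron-rich syringyl ring, to dehydration, or to scrambling at C8′ through a styrene. The fallback replaces the cationic closure by an anionic one; it sets out from 5 and 6 and comes back at 10. Claisen–Schmidt-type aldol condensation (KOtBu, THF, −20 °C to rt) gives the (E)-benzylidene hydroxy lactone F1. Under the same basic conditions, or with DBU in MeCN after isolation, the C7′ alkoxide transposes the lactone to the hydroxymethyl (E)-benzylidene lactone F2. Its primary alkoxide then closes the tetrahydrofuran by reversible 5-exo-trig oxa-Michael addition (aryl exo under thermodynamic control), and protonation of the ring-fusion enolate on the convex face gives 10.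

Step 3. The enolate 11 may open by β-elimination of the ring oxygen, or the hindered ring-fusion carbon may react sluggishly. The fallback uses the ring-opened form on purpose; it sets out from 10 and comes back at 12. KN(SiMe3)2 in THF, −78 to 0 °C, followed by TBSCl, gives the O-silylated (E)-benzylidene lactone F3. Dimethyldioxirane in acetone epoxidises the exocyclic alkene on the face anti to the cis-disposed CH2OTBS and aryl groups, giving the spiro-epoxide F4. Bu4NF in THF then frees the primary alkoxide, which opens the epoxide at the benzylic carbon C7 (5-exo, inversion). This closes the tetrahydrofuran and leaves the epoxide oxygen as the convex-face C8 hydroxyl, which is 12 with the same C7 and C8 configurations as in the main route.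

Step 4. The C7–O ether next to the quaternary carbinol may resist hydrogenolysis, and adding acid to force it risks aryltetralin formation. The fallback splits the reduction into an ionic and a catalytic stage; it sets out from 12 and comes back at 13. Et3SiH (5 equiv) with BF3·OEt2 in CH2Cl2, −40 to 0 °C, reduces the p-benzyloxybenzyl ether through its quinone-methide-type cation (excess silane at low temperature to outrun arene attack) and gives the hydroxymethyl γ-aryl lactone F5. H2 (1 bar), Pd/C, EtOAc–MeOH then only has to remove the benzyl ethers and cleave the benzylic lactone C7′–O bond, giving 13, which lactonises to 14.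

**Further compounds**
F1 | step 2 | (3E,4R)-3-[4-(benzyloxy)-3-methoxybenzylidene]-4-{(R)-[4-(benzyloxy)-3,5-dimethoxyphenyl](hydroxy)methyl}oxolan-2-one | O=C1OC[C@H]([C@@H](O)c2cc(OC)c(OCc3ccccc3)c(OC)c2)/C1=C\c1ccc(OCc2ccccc2)c(OC)c1
F2 | step 2 | (3E,4R,5R)-5-[4-(benzyloxy)-3,5-dimethoxyphenyl]-3-[4-(benzyloxy)-3-methoxybenzylidene]-4-(hydroxymethyl)oxolan-2-one | O=C1O[C@@H](c2cc(OC)c(OCc3ccccc3)c(OC)c2)[C@@H](CO)/C1=C\c1ccc(OCc2ccccc2)c(OC)c1
F3 | step 3 | (3E,4R,5R)-5-[4-(benzyloxy)-3,5-dimethoxyphenyl]-3-[4-(benzyloxy)-3-methoxybenzylidene]-4-{[(tert-butyldimethylsilyl)oxy]methyl}oxolan-2-one | O=C1O[C@@H](c2cc(OC)c(OCc3ccccc3)c(OC)c2)[C@@H](CO[Si](C)(C)C(C)(C)C)/C1=C\c1ccc(OCc2ccccc2)c(OC)c1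
F4 | step 3 | C7,C8-spiro-epoxide of F3 (oxirane oxygen anti to the CH2OTBS group) | O=C1O[C@@H](c3cc(OC)c(OCc4ccccc4)c(OC)c3)[C@@H](CO[Si](C)(C)C(C)(C)C)[C@]12O[C@H]2c1ccc(OCc2ccccc2)c(OC)c1
F5 | step 4 | (3S,4R,5R)-5-[4-(benzyloxy)-3,5-dimethoxyphenyl]-3-[4-(benzyloxy)-3-methoxybenzyl]-3-hydroxy-4-(hydroxymethyl)oxolan-2-one | O=C1O[C@@H](c2cc(OC)c(OCc3ccccc3)c(OC)c2)[C@@H](CO)[C@@]1(O)Cc1ccc(OCc2ccccc2)c(OC)c1
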